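**Retrosynthetic overview**
1. Last ring: the 15-membered lactone is closed by C1–O21 macrolactonisation of seco acid 20; the free 17-OH cannot compete because it would need a strained 11-membered ring.
2. C16–C17: asymmetric alkynylation of chlorolactol 16 by terminal alkyne 13 joins the two halves. The lactone ring of 15/16 fixes the C18=C19(Cl) geometry, and semihydrogenation then gives the (15Z)-alkene.
3. Key step: both remaining C–N bonds are made in one pot from nitro enal 9. Nitro reduction, aza-Michael closure (N–C5, ring B, sets C5), then aza-Michael/Horner–Wadsworth–Emmons annulation with a phosphonoacrylate (N–C23 and C2=C3, ring C).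
4. C9 (quaternary, nitrogen-bearing): nitronate Michael addition to acrolein, trans to the C13 branch. C13/C14: organocatalytic Michael addition of propanal to 1-nitrocyclopentene.
5. Ring order: ring A (cyclopentane, bought) → ring B → ring C (same pot) → macrolactone.

Assumption: the SMILES defines the target ((5R,9S,13R,14S,17R), 15Z, 18E, Cl on C19), and 1-nitrocyclopent-1-ene and dihydro-2H-pyran-2,4(3H)-dione are taken as catalogue chemicals.

Atom labels used below: C1 lactone carbonyl, C2=C3 ring C alkene, C4, C5 (N–CH), C6–C8, C9 (spiro, N-bearing), C10–C12, C13 (ring A CH), C14 (CHMe), C15=C16, C17 (carbinol), C18=C19(Cl), C20, C21 (OCH2), C23 (NCH2).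

**Step 1**
Reactants: 1 1-nitrocyclopent-1-ene; 2 propanal
Product: 3 (2R)-2-[(1R)-2-nitrocyclopentyl]propanal
Conditions: (S)-2-[diphenyl(trimethylsilyloxy)methyl]pyrrolidine (10 mol %), 4-nitrophenol (20 mol %), 2 (3 equiv), toluene (2 M), 0 °C to rt
Reagents that add atoms: none
Why: Enamine-catalysed asymmetric Michael addition (Hayashi–Jørgensen type): the anti-enamine of propanal, shielded on one face by the diarylsilyloxymethyl group, adds through the acyclic synclinal transition state to the β-carbon of the nitroalkene, which sets C14 and C13 in the syn relationship with the absolute sense known for nitrostyrenes; the nitro-bearing carbon stays an epimer mixture that is erased in step 3.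

**Step 2**
Reactants: 3 (2R)-2-[(1R)-2-nitrocyclopentyl]propanal
Product: 4 (1R)-1-[(2R)-but-3-yn-2-yl]-2-nitrocyclopentane
Conditions: dimethyl (1-diazo-2-oxopropyl)phosphonate, K2CO3, MeOH, 0 °C to rt
Reagents that add atoms: dimethyl (1-diazo-2-oxopropyl)phosphonate, CC(=O)C(=[N+]=[N-])P(=O)(OC)OC
Why: Ohira–Bestmann (Seyferth–Gilbert) homologation turns the aldehyde into the terminal alkyne under conditions mild enough to keep the α-methyl centre C14, and the reversible nitronate formation at the other centre is of no consequence.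

**Step 3**
Reactants: 4 (1R)-1-[(2R)-but-3-yn-2-yl]-2-nitrocyclopentane; 5 prop-2-enal
Product: 6 3-[(1S,2R)-2-[(2R)-but-3-yn-2-yl]-1-nitrocyclopentyl]propanal
Conditions: DBU (0.2 equiv), MeCN, −20 to 0 °C
Reagents that add atoms: none
Why: Nitro-Michael addition: the planar nitronate is alkylated by acrolein on the face opposite to the branched C13 substituent, so the new C9–C8 bond is trans to C14 and the nitro group (the future nitrogen) is cis to C14, which fixes the quaternary centre C9.

**Step 4**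
Reactants: 6 3-[(1S,2R)-2-[(2R)-but-3-yn-2-yl]-1-nitrocyclopentyl]propanal
Product: 7 2-[(2Z)-5-[(1S,2R)-2-[(2R)-but-3-yn-2-yl]-1-nitrocyclopentyl]pent-2-en-1-yl]-1,3-dioxolane
Conditions: [2-(1,3-dioxolan-2-yl)ethyl]triphenylphosphonium bromide, KN(SiMe3)2, THF, −78 °C to rt
Reagents that add atoms: [2-(1,3-dioxolan-2-yl)ethyl]triphenylphosphonium bromide, [Br-].C1COC(CC[P+](c2ccccc2)(c2ccccc2)c2ccccc2)O1
Why: Wittig olefination with a non-stabilised ylide brings in C3–C5 as a masked aldehyde and gives the (Z)-alkene; the tertiary nitro group and the alkyne are inert to the ylide and no stereocentre is formed.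

**Step 5**
Reactants: 7 2-[(2Z)-5-[(1S,2R)-2-[(2R)-but-3-yn-2-yl]-1-nitrocyclopentyl]pent-2-en-1-yl]-1,3-dioxolane
Product: 9 (2E)-6-[(1S,2R)-2-[(2R)-but-3-yn-2-yl]-1-nitrocyclopentyl]hex-2-enal, via skipped enal 8 (not isolated)
Conditions: 2 M HCl, THF, 40 °C; then Et3N (0.3 equiv), CH2Cl2, rt
Reagents that add atoms: water, O
Why: Acetal hydrolysis frees the β,γ-unsaturated aldehyde, which moves into conjugation through its dienol(ate) to give the thermodynamically preferred (E)-α,β-enal with C6 now saturated; no stereocentre is touched.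

**Step 6**
Reactants: 9 (2E)-6-[(1S,2R)-2-[(2R)-but-3-yn-2-yl]-1-nitrocyclopentyl]hex-2-enal
Product: 13 ethyl (1S,2R,9a'R)-2-[(2R)-but-3-yn-2-yl]-1',2',3',6',9',9a'-hexahydrospiro[cyclopentane-1,4'-quinolizine]-7'-carboxylate, via amino enal 10 (not isolated), via amino aldehyde 11 (not isolated), via phosphonate adduct 12 (not isolated)
Conditions: Zn, AcOH, THF, 0 °C to rt; filter, evaporate; then ethyl 2-(diethoxyphosphoryl)acrylate, K2CO3, 18-crown-6 (cat.), MeCN, rt to 45 °C
Reagents that add atoms: ethyl 2-(diethoxyphosphoryl)acrylate, C=C(C(=O)OCC)P(=O)(OCC)OCC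
Why: Nitro reduction releases the primary amine, which closes ring B by reversible 6-exo aza-Michael addition (N–C5), so that C5 settles under thermodynamic control with its CH2CHO arm and the C13 branch of the spiro centre both equatorial (5R); the hindered secondary amine then adds to the phosphonoacrylate (N–C23) and the phosphonate carbanion closes ring C by intramolecular Horner–Wadsworth–Emmons olefination on the aldehyde (C2=C3).

**Step 7**
Reactants: 14 dihydro-2H-pyran-2,4(3H)-dione
Product: 15 4-chloro-5,6-dihydro-2H-pyran-2-one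
Conditions: (COCl)2, DMF (cat.), CH2Cl2, 0 °C to rt
Reagents that add atoms: oxalyl chloride, O=C(Cl)C(=O)Cl
Why: Vilsmeier-type deoxychlorination of the enol form of the β-keto lactone (vinylogous acid to vinylogous acid chloride) gives the β-chloro enoate, and the ring locks C17 and C20 cis across the future C18=C19 bond.

**Step 8**
Reactants: 15 4-chloro-5,6-dihydro-2H-pyran-2-one
Product: 16 4-chloro-5,6-dihydro-2H-pyran-2-ol
Conditions: i-Bu2AlH (1.1 equiv), CH2Cl2, −78 °C
Reagents that add atoms: none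
Why: 1,2-Reduction of the lactone by i-Bu2AlH stops at the aluminium hemiacetal at −78 °C and gives the lactol, a storable cyclic form of the cis-configured hydroxy enal.

**Step 9**
Reactants: 13 ethyl (1S,2R,9a'R)-2-[(2R)-but-3-yn-2-yl]-1',2',3',6',9',9a'-hexahydrospiro[cyclopentane-1,4'-quinolizine]-7'-carboxylate; 16 4-chloro-5,6-dihydro-2H-pyran-2-ol
Product: 18 ethyl (1S,2R,9a'R)-2-[(2R,5S,6E)-7-chloro-5,9-dihydroxynon-6-en-3-yn-2-yl]-1',2',3',6',9',9a'-hexahydrospiro[cyclopentane-1,4'-quinolizine]-7'-carboxylate, via open hydroxy enal 17 (not isolated)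
Conditions: Me2Zn (3.5 equiv), (R,R)-ProPhenol (2,6-bis{[(2R)-2-(hydroxydiphenylmethyl)pyrrolidin-1-yl]methyl}-4-methylphenol, 20 mol %), Ph3P=O (40 mol %), 16 (2 equiv), toluene, 0 °C to rt
Reagents that add atoms: none
Why: Proposed new method: a free lactol is used directly as the aldehyde partner in the dinuclear zinc–ProPhenol alkynylation; Me2Zn converts 13 into its alkynylzinc and 16 into a zinc lactolate that opens reversibly to the zinc alkoxide of conjugated enal 17 (ring–chain tautomerism, pulled by conjugation and by consumption), the aldehyde binds in the chiral dinuclear zinc pocket and receives the alkynyl group on one enantioface, which forms the C16–C17 bond, sets C17 by catalyst control (the (R,R) ligand is the working choice and is replaced by its antipode if a Mosher ester of the first run shows the 17-epimer) and frees the C21 hydroxyl without a protecting group; the closest known reactions are the zinc–ProPhenol alkynylation of α,β-unsaturated aldehydes and the addition of Grignard or Wittig reagents to lactols through their open form.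

**Step 10**
Reactants: 18 ethyl (1S,2R,9a'R)-2-[(2R,5S,6E)-7-chloro-5,9-dihydroxynon-6-en-3-yn-2-yl]-1',2',3',6',9',9a'-hexahydrospiro[cyclopentane-1,4'-quinolizine]-7'-carboxylate
Product: 19 ethyl (1S,2R,9a'R)-2-[(2S,3Z,5R,6E)-7-chloro-5,9-dihydroxynona-3,6-dien-2-yl]-1',2',3',6',9',9a'-hexahydrospiro[cyclopentane-1,4'-quinolizine]-7'-carboxylate
Conditions: H2 (1 atm), Pd/CaCO3 poisoned with Pb(OAc)2, quinoline, EtOAc, rt
Reagents that add atoms: none
Why: Lindlar semihydrogenation adds H2 syn to the alkyne and gives the (15Z)-alkene, while the vinyl chloride and the trisubstituted enoate are not reduced over poisoned palladium; C14 and C17 keep their spatial arrangement and only their descriptors change.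

**Step 11**
Reactants: 19 ethyl (1S,2R,9a'R)-2-[(2S,3Z,5R,6E)-7-chloro-5,9-dihydroxynona-3,6-dien-2-yl]-1',2',3',6',9',9a'-hexahydrospiro[cyclopentane-1,4'-quinolizine]-7'-carboxylate
Product: 20 (1S,2R,9a'R)-2-[(2S,3Z,5R,6E)-7-chloro-5,9-dihydroxynona-3,6-dien-2-yl]-1',2',3',6',9',9a'-hexahydrospiro[cyclopentane-1,4'-quinolizine]-7'-carboxylic acid
Conditions: LiOH, THF–MeOH–H2O, rt; then 1 M HCl to pH 6
Reagents that add atoms: lithium hydroxide, [Li+].[OH-]
Why: Saponification of the conjugated ethyl ester; the vinyl chloride and the bis-allylic alcohol are stable to LiOH and no stereocentre is α to the carboxylate.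

**Step 12**
Reactants: 20 (1S,2R,9a'R)-2-[(2S,3Z,5R,6E)-7-chloro-5,9-dihydroxynona-3,6-dien-2-yl]-1',2',3',6',9',9a'-hexahydrospiro[cyclopentane-1,4'-quinolizine]-7'-carboxylic acid
Product: 21 CNP0129639.4
Conditions: 2-methyl-6-nitrobenzoic anhydride (1.3 equiv), DMAP (3 equiv), Et3N, CH2Cl2 (1 mM, slow addition of 20), rt
Reagents that add atoms: none
Why: Shiina macrolactonisation (mixed anhydride, acyl transfer by DMAP, high dilution) forms the C1–O21 bond at the primary hydroxyl; acylation of the secondary 17-OH would need a strained 11-membered ring containing the (Z)-alkene, and no stereocentre is affected.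

**Compound list**
1 | 1-nitrocyclopent-1-ene | O=[N+]([O-])C1=CCCC1 | starting material
2 | propanal | CCC=O | starting material
3 | (2R)-2-[(1R)-2-nitrocyclopentyl]propanal (both epimers at the nitro-bearing carbon) | C[C@H]([C@H]1CCCC1[N+](=O)[O-])C=O | intermediate
4 | (1R)-1-[(2R)-but-3-yn-2-yl]-2-nitrocyclopentane (both epimers at C2) | C[C@H]([C@H]1CCCC1[N+](=O)[O-])C#C | intermediate
5 | prop-2-enal (acrolein) | C=CC=O | starting material
6 | 3-[(1S,2R)-2-[(2R)-but-3-yn-2-yl]-1-nitrocyclopentyl]propanal (nitro cis to the butynyl branch) | C[C@H]([C@H]1CCC[C@@]1(CCC=O)[N+](=O)[O-])C#C | intermediate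
7 | 2-[(2Z)-5-[(1S,2R)-2-[(2R)-but-3-yn-2-yl]-1-nitrocyclopentyl]pent-2-en-1-yl]-1,3-dioxolane | C[C@H]([C@H]1CCC[C@@]1(CC/C=C\CC2OCCO2)[N+](=O)[O-])C#C | intermediate
8 | (3Z)-6-[(1S,2R)-2-[(2R)-but-3-yn-2-yl]-1-nitrocyclopentyl]hex-3-enal (not isolated) | C[C@H]([C@H]1CCC[C@@]1(CC/C=C\CC=O)[N+](=O)[O-])C#C | intermediate
9 | (2E)-6-[(1S,2R)-2-[(2R)-but-3-yn-2-yl]-1-nitrocyclopentyl]hex-2-enal | C[C@H]([C@H]1CCC[C@@]1(CCC/C=C/C=O)[N+](=O)[O-])C#C | intermediate
10 | (2E)-6-[(1S,2R)-1-amino-2-[(2R)-but-3-yn-2-yl]cyclopentyl]hex-2-enal (not isolated) | C[C@H]([C@H]1CCC[C@@]1(CCC/C=C/C=O)N)C#C | intermediate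
11 | 2-[(1R,5S,7R)-1-[(2R)-but-3-yn-2-yl]-6-azaspiro[4.5]decan-7-yl]acetaldehyde (not isolated) | O=CC[C@H]1CCC[C@]2(CCC[C@@H]2[C@@H](C)C#C)N1 | intermediate
12 | ethyl 3-[(1R,5S,7R)-1-[(2R)-but-3-yn-2-yl]-7-(2-oxoethyl)-6-azaspiro[4.5]decan-6-yl]-2-(diethoxyphosphoryl)propanoate (not isolated; phosphonate carbon unassigned) | O=CC[C@H]1CCC[C@]2(CCC[C@@H]2[C@@H](C)C#C)N1CC(C(=O)OCC)P(=O)(OCC)OCC | intermediate
13 | ethyl (1S,2R,9a'R)-2-[(2R)-but-3-yn-2-yl]-1',2',3',6',9',9a'-hexahydrospiro[cyclopentane-1,4'-quinolizine]-7'-carboxylate | CCOC(=O)C1=CC[C@H]2CCC[C@]3(CCC[C@@H]3[C@@H](C)C#C)N2C1 | intermediate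
14 | dihydro-2H-pyran-2,4(3H)-dione | O=C1CC(=O)CCO1 | starting material
15 | 4-chloro-5,6-dihydro-2H-pyran-2-one | O=C1C=C(Cl)CCO1 | intermediate
16 | 4-chloro-5,6-dihydro-2H-pyran-2-ol (racemic lactol) | OC1C=C(Cl)CCO1 | intermediate
17 | (2E)-3-chloro-5-hydroxypent-2-enal (open form of 16, CHO and CH2CH2OH cis, present as its zinc alkoxide, not isolated) | O=C/C=C(/Cl)CCO | intermediate
18 | ethyl (1S,2R,9a'R)-2-[(2R,5S,6E)-7-chloro-5,9-dihydroxynon-6-en-3-yn-2-yl]-1',2',3',6',9',9a'-hexahydrospiro[cyclopentane-1,4'-quinolizine]-7'-carboxylate (C17 already in the target's spatial arrangement) | CCOC(=O)C1=CC[C@H]2CCC[C@]3(CCC[C@@H]3[C@@H](C)C#C[C@@H](O)/C=C(/Cl)CCO)N2C1 | intermediate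
19 | ethyl (1S,2R,9a'R)-2-[(2S,3Z,5R,6E)-7-chloro-5,9-dihydroxynona-3,6-dien-2-yl]-1',2',3',6',9',9a'-hexahydrospiro[cyclopentane-1,4'-quinolizine]-7'-carboxylate | CCOC(=O)C1=CC[C@H]2CCC[C@]3(CCC[C@@H]3[C@@H](C)/C=C\[C@@H](O)/C=C(/Cl)CCO)N2C1 | intermediate
20 | (1S,2R,9a'R)-2-[(2S,3Z,5R,6E)-7-chloro-5,9-dihydroxynona-3,6-dien-2-yl]-1',2',3',6',9',9a'-hexahydrospiro[cyclopentane-1,4'-quinolizine]-7'-carboxylic acid (seco acid) | OC(=O)C1=CC[C@H]2CCC[C@]3(CCC[C@@H]3[C@@H](C)/C=C\[C@@H](O)/C=C(/Cl)CCO)N2C1 | intermediate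
21 | CNP0129639.4, the (5R,9S,13R,14S,17R)-15Z,18E macrolactone | C[C@H]1/C=C\[C@@H](O)/C=C(/Cl)CCOC(=O)C2=CC[C@H]3CCC[C@]4(CCC[C@H]14)N3C2 | target

**Step count and risks**
Total step count: 12 (ten on the main line, two for the chlorolactol). Longest linear sequence: 10 steps (steps 1–6 and 9–12).

Most likely to fail, first: step 9, the new lactol alkynylation. The closed lactol may react slowly, or facial control may be poor with a zinc alkoxide tethered to the aldehyde. The fallback uses known chemistry and sets out from 13 and chlorolactone 15. Alkyne 13 is deprotonated with LiN(SiMe3)2 (THF, −78 °C) and added to the lactone carbonyl of 15. Ring opening gives the hydroxy ynone ethyl (1S,2R,9a'R)-2-[(2R,6E)-7-chloro-9-hydroxy-5-oxonon-6-en-3-yn-2-yl]-1',2',3',6',9',9a'-hexahydrospiro[cyclopentane-1,4'-quinolizine]-7'-carboxylate F2. Corey–Bakshi–Shibata reduction ((S)-2-methyl-CBS-oxazaborolidine, BH3·SMe2, alkynyl as the small group) then gives 18, where the route is rejoined.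

Second: step 6, the one-pot reduction and double C–N annulation. Zinc may attack the enal, or the β-amino aldehyde may decompose before it is trapped. The fallback changes the order and sets out from acetal 7. The nitro group is reduced first (Zn, AcOH) to the stable, isolable amine (1S,2R)-2-[(2R)-but-3-yn-2-yl]-1-[(3Z)-5-(1,3-dioxolan-2-yl)pent-3-en-1-yl]cyclopentan-1-amine F1. Aqueous HCl then unmasks and conjugates the aldehyde on the protonated amine (the salt of 10). Neutralisation with K2CO3 triggers aza-Michael closure to 11, and ethyl 2-(diethoxyphosphoryl)acrylate with K2CO3 gives 13 through 12, where the route is rejoined.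

Third: step 12, macrolactonisation with the 17-OH free. Oligomers or acylation at O17 are the risks. The fallback closes the ring before the semihydrogenation and sets out from alkyne diol 18. LiOH hydrolysis gives (1S,2R,9a'R)-2-[(2R,5S,6E)-7-chloro-5,9-dihydroxynon-6-en-3-yn-2-yl]-1',2',3',6',9',9a'-hexahydrospiro[cyclopentane-1,4'-quinolizine]-7'-carboxylic acid F3. Shiina lactonisation, where the rigid C14–C15≡C16–C17 rod strongly disfavours ring closure at O17, gives the 15,16-didehydro macrolactone (C15≡C16 analogue of the target) F4. Semihydrogenation over Pb(OAc)2-poisoned Pd/CaCO3 then gives 21 directly.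

**Further compounds**
F1 | step 6 | (1S,2R)-2-[(2R)-but-3-yn-2-yl]-1-[(3Z)-5-(1,3-dioxolan-2-yl)pent-3-en-1-yl]cyclopentan-1-amine | C[C@H]([C@H]1CCC[C@@]1(CC/C=C\CC2OCCO2)N)C#C
F2 | step 9 | ethyl (1S,2R,9a'R)-2-[(2R,6E)-7-chloro-9-hydroxy-5-oxonon-6-en-3-yn-2-yl]-1',2',3',6',9',9a'-hexahydrospiro[cyclopentane-1,4'-quinolizine]-7'-carboxylate | CCOC(=O)C1=CC[C@H]2CCC[C@]3(CCC[C@@H]3[C@@H](C)C#CC(=O)/C=C(/Cl)CCO)N2C1
F3 | step 12 | (1S,2R,9a'R)-2-[(2R,5S,6E)-7-chloro-5,9-dihydroxynon-6-en-3-yn-2-yl]-1',2',3',6',9',9a'-hexahydrospiro[cyclopentane-1,4'-quinolizine]-7'-carboxylic acid | OC(=O)C1=CC[C@H]2CCC[C@]3(CCC[C@@H]3[C@@H](C)C#C[C@@H](O)/C=C(/Cl)CCO)N2C1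
F4 | step 12 | 15,16-didehydro macrolactone (C15≡C16 analogue of 21) | C[C@H]1C#C[C@@H](O)/C=C(/Cl)CCOC(=O)C2=CC[C@H]3CCC[C@]4(CCC[C@H]14)N3C2
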